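Zeta is the run to read first: its last two readings of substrate are 22% and 19%, and the last stands beside 40% of target at 1 M of reagent.

| flask | substrate | reagent | temperature | remark | time |
|---|---|---|---|---|---|
| delta | 0.20 M | 0.25 M | 2 °C | run made earlier |  |
| zeta | 0.20 M | 1 M | 52 °C | run made earlier |  |
| theta | 0.30 M | 0.50 M | 2 °C | run made earlier |  |
| red | 0.20 M | 0.500 M | 40 °C |  | 1.0 h |
| grey | 0.20 M | 0.500 M | 10 °C |  | 1.0 h |
| ochre | 0.20 M | 0.500 M | −20 °C |  | 1.0 h |
| teal | 0.20 M | 0.500 M | 70 °C |  | 1.0 h |

delta run (percent of the substrate charged)

| time / h | target / % | substrate / % |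
|---|---|---|
| 0.833 | 2 | 99 |
| 1.50 | 0 | 96 |
| 2.50 | 0 | 95 |
| 3.00 | 0 | 96 |
| 4.00 | 2 | 92 |
| 5.00 | 2 | 88 |

zeta run (percent of the substrate charged)

| time / min | target / % | substrate / % |
|---|---|---|
| 2.00 | 15 | 75 |
| 3.00 | 22 | 66 |
| 6.00 | 31 | 43 |
| 12.0 | 44 | 29 |
| 15.0 | 43 | 22 |
| 30.0 | 40 | 19 |

theta run (percent of the substrate charged)

| time / h | target / % | substrate / % |
|---|---|---|
| 1.00 | 3 | 98 |
| 2.00 | 3 | 96 |
| 3.00 | 2 | 90 |
| 4.00 | 6 | 84 |
| 5.00 | 6 | 84 |

(standard deviation of a reading: 2 percentage points)

- the flask with the highest amount of target, in percent of the substrate charged ("all alike" if they lie within 1.5 percentage points) (red / grey / ochre / teal / all alike)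
- final target, as a percentage of the substrate charged, in red
- final target, as a percentage of the substrate charged, in grey
- final target, as a percentage of the substrate charged, in ochre
- final target, as a percentage of the substrate charged, in teal

- a species is counted by the substrate in it: one self-condensation product counts as two
- the earlier runs were read with a standard deviation of 2 percentage points
- steps thought possible: substrate + reagent <-> target; substrate + reagent <-> isomer of the product A; target <-> isomer of the product B; 2 substrate -> self-condensation product

Target forms from substrate and reagent, and in red reagent is charged at 2.50 times the substrate, so I take its level as nearly constant and treat the step as pseudo-first-order in substrate. From zeta I therefore keep 2.11 M⁻¹, the holding ratio: the fraction of the charge in target, over the fraction in substrate, per molar of reagent, an apparent equilibrium constant as read. Taken over unchanged from zeta's 52 °C to red's 40 °C, which is my assumption, it gives in red target over substrate of 1.05. Zeta's pair of target and substrate shrinks from 90.0% to 59.0%, and if red's pair ends at that last level, my reckoning puts target in red at 30.3%. Teal is hotter, so I expect the same ratio on a smaller pair. Delta and theta show 2% and 6% of target after hours, so I expect little in grey and ochre, and I commit to red as the highest.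

The forecast also names red, with 34% in red, 3.5% in grey, 0.1% in ochre and 24% in teal, teal being “equilibrated quickly, but with a less favourable equilibrium and a faster drain”.

The flasks give red as the highest: 27.5% in red, 2.44% in grey, 0.0339% in ochre and 7.24% in teal.

    substrate + reagent ⇌ target (K = 2.00 M⁻¹, k = 0.510 M⁻¹ min⁻¹, Ea = 86.0 kJ mol⁻¹, ΔH = −9.00 kJ mol⁻¹)
    substrate + reagent ⇌ isomer of the product A (K = 4.90 M⁻¹, k = 0.100 M⁻¹ min⁻¹, Ea = 70.0 kJ mol⁻¹, ΔH = −67.0 kJ mol⁻¹)
    target ⇌ isomer of the product B (K = 1.70, k = 0.0170 min⁻¹, Ea = 111 kJ mol⁻¹, ΔH = 16.0 kJ mol⁻¹)
    2 substrate → self-condensation product (k = 0.520 M⁻¹ min⁻¹, Ea = 78.0 kJ mol⁻¹)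
    (constants at 70 °C)

Target over substrate is 0.904 in red and 0.862 in teal, against my 1.05, but teal's pair is down to 15.6%, so the pair is what to watch. A teal run with the falling back of target to substrate and reagent taken away ends at 36.1% instead of 7.24%, the largest single effect, though not the whole story.

In the neighbour of red charged with 0.20 M of reagent, the holding ratio gives target over substrate of 0.422, hence 17.5% of target on zeta's pair. That flask computes to 13.1% of target beside 42.2% of substrate, with reagent at 0.161 M at the end against the 0.20 M I reckoned with.

The earlier runs and the new flask stem from a simulated flask from invented constants; scatter was added.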